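## The problem

The target (34) is a 15-membered macrolide. A 4-hydroxybenzoate bridges, through its carboxyl group and its ortho carbon, the two ends of a C15 terpenoid chain (numbered C1', the benzylic CH2, to C15', the gem-dimethyl ether carbon). The chain is folded into a bromocyclohexene (C2'–C7', tetrasubstituted C2'=C3' alkene, quaternary C7') and a 2,2,6-trisubstituted tetrahydropyran (ring oxygen, C11'–C15').

The five stereocentres form two clusters, C6'(Br)/C7' and C10'(Br)/C11'(O)/C14'(O), separated by the C8'–C9' ethylene. Neither cluster can direct the other, so each needs its own source of absolute configuration.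

Inside the clusters the relationships point to mechanism. Br at C6' is cis to the C7' methyl and trans to the chain, as after an anti addition across a ring alkene. C10'–Br and C11'–O are related as after an anti addition to a (Z)-C10'=C11' alkene. C14' is 1,4 to C11' and needs reagent control.

Both bromides are secondary and flanked by fully substituted carbons, so they must come from electrophilic bromine, not from displacement. Once made they are fragile: a C2' ketone beta to C6'–Br invites Grob fragmentation when a nucleophile adds, and a free C11' alkoxide next to C10'–Br closes to an epoxide.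

The tetrasubstituted alkene would compete for any Br+ reagent. As part of an ortho-allylphenol it also cyclises to a chroman in acid. It must therefore appear after the last bromination, and the end game must avoid acid.

The enabling feature is that C14' lies three carbons from C11'. The C10'–C14' segment is therefore the bromolactonization product of a (Z)-4-methylalk-4-enoic acid: the lactone oxygen is the future tetrahydropyran oxygen and the lactone carbonyl carbon is C14'.

## Retrosynthesis

**Phenol and macrocycle.** The phenol of 34 is carried as its silyl ether 33, removable with buffered fluoride. In 33 the C14'O–C(=O)Ar ester bond is cut, giving seco acid 31. The neighbouring option, closing the ring at C1'–C2', would require a benzylic organometal to be generated inside a molecule with two alkyl bromides and used at high dilution. Lactonization is the better-practised ring closure and lets the hindered C–C coupling be run intermolecularly with excess reagent. The forward step must acylate a hindered secondary hydroxyl at high dilution.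

**C1'–C2' bond.** Seco acid 31 is cut between the benzylic carbon and C2', giving enol triflate 25 and benzylic bromide 28 (from 4-hydroxy-3-methylbenzoic acid 26 via 27). The triflate serves three purposes: it is the coupling handle, it masks the C2' ketone against nucleophiles and fragmentation, and it is too electron-poor to react with Br+. The whole arene is removed in one cut. The coupling must succeed at a tetrasubstituted triflate next to a quaternary carbon and tolerate a free hydroxyl.

**Tetrahydropyran.** In 25 the O–C15' bond is cut, leading to diol 23 with an isopropenyl group. Closing the ring by Markovnikov addition of the C11' hydroxyl to C15' gives only the six-membered ether. The alternative, opening a C14'–C15' epoxide, would split between five- and six-membered ethers. The forward step must select the 1,1-disubstituted alkene and spare the bromides.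

**C14'–C15' bond and C14' configuration.** Diol 23 comes from enone 21 by reagent-controlled reduction, and 21 from Weinreb amide 20 by addition of an isopropenyl nucleophile. Amide 20 is the opened, O-silylated form of lactone 18. The silyl ether prevents both relactonization and epoxide closure onto C10'–Br.

**Key disconnection.** In 18 the C10'–Br and C11'–O bonds are cut together, giving (Z)-alkenoic acid 17. Two stereocentres and the lactone ring are traded for one alkene geometry. The spectator end of 17 is the enol triflate rather than a ketone, for the reasons given above. The forward step needs catalyst-controlled facial selectivity and no competing alkene.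

**(Z)-Acid chain.** Acid 17 comes from ester 16. The C12'–C13' bond of 16 is cut to allylic bromide 15 and an acetate enolate. Bromide 15 goes back through alcohol 14 to (Z)-enoate 13, whose C10'=C11' bond is cut to aldehyde 11 and phosphonate 12. Still–Gennari olefination is the most reliable source of a (Z)-trisubstituted alkene of this pattern.

**Ring end.** Aldehyde 11 comes from alcohol 10 and this from the allyl group of enol triflate 8. Triflate 8 derives from ketone 6, the C3'-methylated form of bromo ketone 4. Methylation and triflation are placed here, on the smallest intermediate, because C3' is the only enolizable position.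

**Bromine and quaternary centre.** In 4 the C6'–Br bond and the C7'–C8' bond are cut together in the sense of a bromonium-induced semipinacol shift, giving tertiary allylic alcohol 3. The anti relationship of bromine and migrating allyl group is then stereospecific. Alcohol 3 comes from 2-methylcyclohex-2-en-1-one (1) and tetraallylstannane (2) by catalytic asymmetric allylation, the one step that sets the absolute configuration of the ring.

## Roads not taken

**Alternative 1:** The cut is at C4'–C5' and C6'–Br. Bromomethyl ketone A1 would undergo copper-catalysed bromine-atom-transfer cyclization (CuBr, tris(2-pyridylmethyl)amine): the C4' radical adds to the vinyl terminus C5' and the C6' radical takes back bromine, giving 4-bromocyclohexanone A2.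

- Merits: ring and C–Br bond form in one redox-neutral step. No Br+ is involved, so the arene can be present from the start, and the hindered triflate coupling of the chosen route is avoided.
- Weak points: the C6' configuration is set by bromine transfer to a cyclohexyl radical beside a quaternary carbon, with little to choose between the two faces. The 6-endo mode must beat 5-exo. A1 needs two preset stereocentres in an open chain, one of which (C2') is later destroyed. The C3' ketone must still become the tetrasubstituted alkene by addition and a regioselective dehydration.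
- Comparison: the chain of A2 ends at C10', so the C10'/C11'/C14' problem is untouched and a bromolactonization would be needed anyway. Alternative 1 is better for bringing the arene in early. The chosen plan sets against it the stereospecific anti shift that fixes C6' relative to C7'.

**Alternative 2:** The cut is at C2'–C7' and C6'–Br across the macrocycle. The 19-membered macrolactone diene A3 would react with the bromonium donor [Et2SBr][SbBrCl5]; the C6'=C7' bromonium is captured by C2', the cyclohexene closes and the ring contracts to the 15-membered acetate A4.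

- Merits: this is biomimetic and clearly shorter. The macrolactonization is done on a flexible, larger ring, and the tetrasubstituted alkene arises directly by proton loss.
- Weak points: the reagent is achiral, so the face of the C6'=C7' alkene must be chosen by the macrocycle conformation, which cannot be predicted. Proton loss from the C3' cation can go three ways. The electron-rich arene can capture the cation. The C10'-bromo tetrahydropyran must be made earlier on a substrate carrying further trisubstituted alkenes, which brings back the site-selectivity problem.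
- Comparison: Alternative 2 wins on step count by a wide margin. The chosen plan sets against it reagent or stereospecific control at every stereocentre and no step that depends on an unknown conformation.

**Alternative 3:** The cut removes two bonds of the benzene ring. In A5 a siloxyalkyne on C1' and a coumalate ester on the C14' oxygen would undergo intramolecular [4+2] cycloaddition and loss of CO2 on heating, forming the arene and the macrocycle at once to give the silyl ether A6.

- Merits: arene regiochemistry follows from the polarity of the two partners. Esterification uses a small acid, and macrocyclization and arene synthesis are merged.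
- Weak points: the siloxyalkyne must be made and carried beside two secondary bromides. The alkynyl unit must still be attached to C2' of the tetrasubstituted alkene, so the hindered coupling is not avoided. The cycloaddition is a high-temperature macrocyclization with a large entropic cost.
- Comparison: all five stereocentres must be in place beforehand, so the stereochemical problem is not addressed. Alternative 3 is more convergent at the end and needs no separate macrolactonization. The chosen plan sets against it ring-closing and coupling steps that can each be optimised separately.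

Key step: step 12

## Route

Assumption: the facial sense of the titanium–BINOL allylation (step 1) and of the oxazaborolidine reduction (step 15) is taken from the accepted models; if either is reversed on these substrates, the mirror-image ligand is used and nothing else changes. The catalyst pseudoenantiomer for the amino-thiocarbamate bromolactonization (step 12) is chosen by trial.

Step 1
Reactants: 1 2-methylcyclohex-2-en-1-one; 2 tetraallylstannane
Product: 3 (1S)-2-methyl-1-(prop-2-en-1-yl)cyclohex-2-en-1-ol
Conditions: Ti(OiPr)4 (20 mol %), (S)-1,1'-bi-2-naphthol (20 mol %), i-PrOH, CH2Cl2, rt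
Reagents that add atoms: none
Why: Catalytic enantioselective 1,2-allylation of a ketone by a titanium–BINOL complex, a reaction type established for 2-substituted cyclic enones. The catalyst distinguishes the sp2 flank (C2 with its methyl group) from the C6 methylene and so sets the carbinol configuration, the only source of absolute configuration for C6' and C7'.

Step 2
Reactants: 3 (1S)-2-methyl-1-(prop-2-en-1-yl)cyclohex-2-en-1-ol
Product: 4 (2S,3S)-3-bromo-2-methyl-2-(prop-2-en-1-yl)cyclohexan-1-one
Conditions: NBS (1.05 equiv), CH2Cl2, −20 → 0 °C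
Reagents that add atoms: N-bromosuccinimide (BrN1C(=O)CCC1=O)
Why: Bromonium-induced semipinacol rearrangement: allylic 1,2-strain holds the allyl group pseudoaxial, so Br+ adds to C3 on the face syn to the hydroxyl and the allyl group shifts from C1 to C2 antiperiplanar to the breaking C–Br+ bond as the carbinol becomes the ketone. Both new centres (C6' and C7') thus follow from the configuration of 3, with Br cis to methyl and trans to the migrated chain; the monosubstituted alkene of the allyl group is far less nucleophilic than the trisubstituted ring alkene.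

Step 3
Reactants: 4 (2S,3S)-3-bromo-2-methyl-2-(prop-2-en-1-yl)cyclohexan-1-one
Product: 6 (2S,3S)-3-bromo-2,6-dimethyl-2-(prop-2-en-1-yl)cyclohexan-1-one (both C6 epimers), via lithium enolate 5 (not isolated)
Conditions: LiN(i-Pr)2, THF, −78 °C; MeI, DMPU, −78 → −20 °C
Reagents that add atoms: iodomethane (CI)
Why: Enolate alkylation; C7' is quaternary, so deprotonation can occur only at C3', and with no hydrogen on C7' the beta-bromide cannot be eliminated. The new C3' centre forms as a mixture and is erased in step 4.

Step 4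
Reactants: 6 (2S,3S)-3-bromo-2,6-dimethyl-2-(prop-2-en-1-yl)cyclohexan-1-one
Product: 8 (5S,6S)-5-bromo-2,6-dimethyl-6-(prop-2-en-1-yl)cyclohex-1-en-1-yl trifluoromethanesulfonate, via potassium enolate 7 (not isolated)
Conditions: KN(SiMe3)2, THF, −78 °C; PhNTf2, −78 → 0 °C
Reagents that add atoms: N-phenylbis(trifluoromethanesulfonimide) (O=S(=O)(N(c1ccccc1)S(=O)(=O)C(F)(F)F)C(F)(F)F)
Why: O-sulfonylation of the only possible (tetrasubstituted) enolate, as practised for 2,2,6-trisubstituted cyclohexanones. The enol triflate places the future C2'=C3' alkene, masks the ketone against hydride, Grignard reagents and Grob fragmentation, and is too electron-poor to react with NBS in step 12.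

Step 5
Reactants: 8 (5S,6S)-5-bromo-2,6-dimethyl-6-(prop-2-en-1-yl)cyclohex-1-en-1-yl trifluoromethanesulfonate
Product: 10 (5S,6S)-5-bromo-6-(3-hydroxypropyl)-2,6-dimethylcyclohex-1-en-1-yl trifluoromethanesulfonate, via B-alkyl-9-borabicyclononane 9 (not isolated)
Conditions: 9-BBN, THF, 0 °C → rt; NaBO3·4H2O, H2O, rt
Reagents that add atoms: sodium perborate ([Na+].[O-]B1OO1)
Why: Anti-Markovnikov hydroboration of the monosubstituted alkene with 9-BBN, followed by mild perborate oxidation. The tetrasubstituted enol triflate is sterically and electronically inert to the borane.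

Step 6
Reactants: 10 (5S,6S)-5-bromo-6-(3-hydroxypropyl)-2,6-dimethylcyclohex-1-en-1-yl trifluoromethanesulfonate
Product: 11 (5S,6S)-5-bromo-2,6-dimethyl-6-(3-oxopropyl)cyclohex-1-en-1-yl trifluoromethanesulfonate
Conditions: Dess–Martin periodinane, CH2Cl2, 0 °C → rt
Reagents that add atoms: none
Why: Dess–Martin oxidation of a primary alcohol to the aldehyde (C10') under neutral conditions that leave the bromide and the triflate untouched.

Step 7
Reactants: 11 (5S,6S)-5-bromo-2,6-dimethyl-6-(3-oxopropyl)cyclohex-1-en-1-yl trifluoromethanesulfonate; 12 methyl 2-[bis(2,2,2-trifluoroethoxy)phosphoryl]propanoate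
Product: 13 methyl (2Z)-5-[(1S,6S)-6-bromo-1,3-dimethyl-2-(trifluoromethanesulfonyloxy)cyclohex-2-en-1-yl]-2-methylpent-2-enoate
Conditions: KN(SiMe3)2, 18-crown-6, THF, −78 °C
Reagents that add atoms: none
Why: Still–Gennari olefination; the trifluoroethyl phosphonate under dissociating conditions gives the kinetic (Z)-trisubstituted enoate. This geometry is what step 12 translates into the C10'/C11' relative configuration.

Step 8
Reactants: 13 methyl (2Z)-5-[(1S,6S)-6-bromo-1,3-dimethyl-2-(trifluoromethanesulfonyloxy)cyclohex-2-en-1-yl]-2-methylpent-2-enoate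
Product: 14 (5S,6S)-5-bromo-6-[(3Z)-5-hydroxy-4-methylpent-3-en-1-yl]-2,6-dimethylcyclohex-1-en-1-yl trifluoromethanesulfonate
Conditions: i-Bu2AlH, CH2Cl2, −78 °C; Rochelle-salt work-up
Reagents that add atoms: none
Why: 1,2-Reduction of the enoate to the allylic alcohol with i-Bu2AlH, with retention of alkene geometry; enol triflates and alkyl bromides tolerate the reagent at −78 °C.

Step 9
Reactants: 14 (5S,6S)-5-bromo-6-[(3Z)-5-hydroxy-4-methylpent-3-en-1-yl]-2,6-dimethylcyclohex-1-en-1-yl trifluoromethanesulfonate
Product: 15 (5S,6S)-5-bromo-6-[(3Z)-5-bromo-4-methylpent-3-en-1-yl]-2,6-dimethylcyclohex-1-en-1-yl trifluoromethanesulfonate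
Conditions: CBr4, PPh3, CH2Cl2, −20 → 0 °C
Reagents that add atoms: tetrabromomethane (BrC(Br)(Br)Br)
Why: Appel bromination of a primary allylic alcohol, which at low temperature proceeds without allylic transposition or (Z)/(E) isomerisation, as in the preparation of neryl bromide from nerol.

Step 10
Reactants: 15 (5S,6S)-5-bromo-6-[(3Z)-5-bromo-4-methylpent-3-en-1-yl]-2,6-dimethylcyclohex-1-en-1-yl trifluoromethanesulfonate
Product: 16 ethyl (4Z)-7-[(1S,6S)-6-bromo-1,3-dimethyl-2-(trifluoromethanesulfonyloxy)cyclohex-2-en-1-yl]-4-methylhept-4-enoate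
Conditions: EtOAc, LiN(i-Pr)2, THF, −78 °C; then 15, DMPU, −78 → −40 °C
Reagents that add atoms: ethyl acetate (CCOC(C)=O)
Why: SN2 alkylation of the lithium enolate of ethyl acetate by the primary allylic bromide forms the C12'–C13' bond and brings in C14' as the ester carbon. The secondary neopentyl-type bromide and the enol triflate do not react with an ester enolate at this temperature.

Step 11
Reactants: 16 ethyl (4Z)-7-[(1S,6S)-6-bromo-1,3-dimethyl-2-(trifluoromethanesulfonyloxy)cyclohex-2-en-1-yl]-4-methylhept-4-enoate
Product: 17 (4Z)-7-[(1S,6S)-6-bromo-1,3-dimethyl-2-(trifluoromethanesulfonyloxy)cyclohex-2-en-1-yl]-4-methylhept-4-enoic acid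
Conditions: LiOH, THF/MeOH/H2O, 0 °C → rt; then 1 M HCl, 0 °C
Reagents that add atoms: lithium hydroxide ([Li+].[OH-])
Why: Saponification of an unhindered primary ester; hydroxide attacks the ester carbonyl much faster than the sulfur of the enol triflate at this temperature. Brief cold acidification avoids proton-induced lactonization of the alkenoic acid.

Step 12
Reactants: 17 (4Z)-7-[(1S,6S)-6-bromo-1,3-dimethyl-2-(trifluoromethanesulfonyloxy)cyclohex-2-en-1-yl]-4-methylhept-4-enoic acid
Product: 18 (5S,6S)-5-bromo-6-{(3R)-3-bromo-3-[(2R)-2-methyl-5-oxooxolan-2-yl]propyl}-2,6-dimethylcyclohex-1-en-1-yl trifluoromethanesulfonate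
Conditions: NBS (1.2 equiv), O-(quinidin-9-yl) or O-(quinin-9-yl) N-(2,4-dimethoxyphenyl)carbamothioate (10 mol %; the pseudoenantiomer that gives the (10'R,11'R)-lactone), CHCl3/toluene, −78 °C, dark
Reagents that add atoms: N-bromosuccinimide (BrN1C(=O)CCC1=O)
Why: The quinuclidine nitrogen of the catalyst relays Br+ from NBS while the thiocarbamate N–H holds the carboxylate, so bromine is delivered to one face of the (Z)-C10'=C11' alkene and the bound carboxylate opens the bromonium ion at C11' from the opposite face. The closest known reaction type is the amino-thiocarbamate-catalysed enantioselective bromolactonization of 4-substituted pent-4-enoic acids and of (Z)-alk-4-enoic acids; a (Z)-trisubstituted alkene lies at the edge of that scope. The gamma-lactone closes in the 5-exo mode with oxygen attacking the tertiary (Markovnikov) carbon C11'; 6-endo attack at C10' is disfavoured electronically. C10' (R) is set by the face to which the catalyst delivers bromine, and C11' (R) follows from it through the anti opening and the (Z) geometry fixed in step 7. The step needs enantiofacial selectivity, which the catalyst supplies independently of the remote C6'/C7' centres. It also needs site selectivity, which is secured because the only other alkene is the electron-poor enol triflate. Low temperature suppresses the uncatalysed background reaction, which would give both anti diastereomers.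

Step 13
Reactants: 18 (5S,6S)-5-bromo-6-{(3R)-3-bromo-3-[(2R)-2-methyl-5-oxooxolan-2-yl]propyl}-2,6-dimethylcyclohex-1-en-1-yl trifluoromethanesulfonate
Product: 20 (4R,5R)-5-bromo-7-[(1S,6S)-6-bromo-1,3-dimethyl-2-(trifluoromethanesulfonyloxy)cyclohex-2-en-1-yl]-N-methoxy-N,4-dimethyl-4-(triethylsilyloxy)heptanamide, via hydroxy Weinreb amide 19 (not isolated)
Conditions: Me(MeO)NH·HCl, AlMe3, CH2Cl2, 0 °C → rt; Rochelle-salt work-up; crude 19: Et3SiOTf, 2,6-lutidine, CH2Cl2, −78 → 0 °C
Reagents that add atoms: N,O-dimethylhydroxylamine hydrochloride (CNOC.Cl); triethylsilyl trifluoromethanesulfonate (CC[Si](CC)(CC)OS(=O)(=O)C(F)(F)F)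
Why: Aluminium-amide aminolysis of the lactone gives the open Weinreb amide as a weakly nucleophilic aluminium alkoxide, which does not close onto C10'–Br. Immediate silylation of the tertiary hydroxyl blocks relactonization and keeps C11'–O capped through the next two steps; neither centre is touched.

Step 14
Reactants: 20 (4R,5R)-5-bromo-7-[(1S,6S)-6-bromo-1,3-dimethyl-2-(trifluoromethanesulfonyloxy)cyclohex-2-en-1-yl]-N-methoxy-N,4-dimethyl-4-(triethylsilyloxy)heptanamide
Product: 21 (5S,6S)-5-bromo-6-[(3R,4R)-3-bromo-4,8-dimethyl-7-oxo-4-(triethylsilyloxy)non-8-en-1-yl]-2,6-dimethylcyclohex-1-en-1-yl trifluoromethanesulfonate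
Conditions: isopropenylmagnesium bromide, THF, −20 → 0 °C; aq. NH4Cl
Reagents that add atoms: isopropenylmagnesium bromide (CC(=C)[Mg]Br)
Why: Grignard addition to a Weinreb amide stops at the chelated tetrahedral intermediate and releases the enone only on work-up, forming the C14'–C15' bond. With the ring ketone masked as the triflate there is no other electrophilic carbonyl.

Step 15
Reactants: 21 (5S,6S)-5-bromo-6-[(3R,4R)-3-bromo-4,8-dimethyl-7-oxo-4-(triethylsilyloxy)non-8-en-1-yl]-2,6-dimethylcyclohex-1-en-1-yl trifluoromethanesulfonate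
Product: 23 (5S,6S)-5-bromo-6-[(3R,4R,7S)-3-bromo-4,7-dihydroxy-4,8-dimethylnon-8-en-1-yl]-2,6-dimethylcyclohex-1-en-1-yl trifluoromethanesulfonate, via silyl-protected allylic alcohol 22 (not isolated)
Conditions: (R)-1-methyl-3,3-diphenyltetrahydro-1H,3H-pyrrolo[1,2-c][1,3,2]oxazaborole ((R)-Me-CBS, 0.5 equiv), catecholborane, toluene, −78 °C; MeOH quench; then HF·pyridine, THF, 0 °C → rt
Reagents that add atoms: none
Why: Corey–Bakshi–Shibata reduction; the oxazaborolidine treats the isopropenyl group as the large substituent and delivers hydride from catecholborane in a 1,2-sense to give the (14'S) alcohol under reagent control, C11' being too remote to interfere. HF·pyridine then cleaves the tertiary silyl ether without generating an alkoxide beside C10'–Br.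

Step 16
Reactants: 23 (5S,6S)-5-bromo-6-[(3R,4R,7S)-3-bromo-4,7-dihydroxy-4,8-dimethylnon-8-en-1-yl]-2,6-dimethylcyclohex-1-en-1-yl trifluoromethanesulfonate
Product: 25 (5S,6S)-5-bromo-6-{(3R)-3-bromo-3-[(2R,5S)-5-hydroxy-2,6,6-trimethyloxan-2-yl]propyl}-2,6-dimethylcyclohex-1-en-1-yl trifluoromethanesulfonate, via organomercury trifluoroacetate 24 (not isolated)
Conditions: Hg(OCOCF3)2, CH2Cl2, −20 → 0 °C; then NaBH4, aq. NaOH, THF, 0 °C
Reagents that add atoms: none
Why: Intramolecular oxymercuration–demercuration; divalent mercury activates the 1,1-disubstituted alkene, the C11' hydroxyl attacks the more substituted carbon C15' in a 6-exo closure, and NaBH4 replaces mercury by hydrogen so that CH2Hg becomes the second methyl group. C15' is not stereogenic in the product, no five-membered ether can form, and the enol triflate is inert to the mercury salt.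

Step 17
Reactants: 26 4-hydroxy-3-methylbenzoic acid
Product: 27 tert-butyldimethylsilyl 4-[(tert-butyldimethylsilyl)oxy]-3-methylbenzoate
Conditions: t-BuMe2SiCl (2.5 equiv), imidazole, DMF, rt
Reagents that add atoms: tert-butyldimethylsilyl chloride (CC(C)(C)[Si](C)(C)Cl)
Why: Standard bis-silylation of a phenol and a carboxylic acid. The silyl ester is later removed by mild aqueous acid, the aryl silyl ether by fluoride, so the two are orthogonal.

Step 18
Reactants: 27 tert-butyldimethylsilyl 4-[(tert-butyldimethylsilyl)oxy]-3-methylbenzoate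
Product: 28 tert-butyldimethylsilyl 3-(bromomethyl)-4-[(tert-butyldimethylsilyl)oxy]benzoate
Conditions: NBS, 2,2'-azobis(2-methylpropionitrile) (cat.), PhCF3, 85 °C
Reagents that add atoms: N-bromosuccinimide (BrN1C(=O)CCC1=O)
Why: Wohl–Ziegler radical bromination at the only benzylic position, as practised on O-protected 3-methyl-4-hydroxybenzoates. The ester group deactivates the ring towards ionic bromination.

Step 19
Reactants: 25 (5S,6S)-5-bromo-6-{(3R)-3-bromo-3-[(2R,5S)-5-hydroxy-2,6,6-trimethyloxan-2-yl]propyl}-2,6-dimethylcyclohex-1-en-1-yl trifluoromethanesulfonate; 28 tert-butyldimethylsilyl 3-(bromomethyl)-4-[(tert-butyldimethylsilyl)oxy]benzoate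
Product: 31 3-{[(5S,6S)-5-bromo-6-{(3R)-3-bromo-3-[(2R,5S)-5-hydroxy-2,6,6-trimethyloxan-2-yl]propyl}-2,6-dimethylcyclohex-1-en-1-yl]methyl}-4-[(tert-butyldimethylsilyl)oxy]benzoic acid, via benzylzinc bromide 29 (not isolated), via coupled silyl ester 30 (not isolated)
Conditions: 28 (3 equiv), Zn dust, LiCl, THF, 0 °C → rt; then 25, Pd(OAc)2 (5 mol %), 2-dicyclohexylphosphino-2',6'-dimethoxybiphenyl (10 mol %), THF, 50 °C; then AcOH/H2O/THF, rt
Reagents that add atoms: none
Why: Negishi coupling; zinc inserts into the benzylic C–Br bond and the benzylzinc bromide, which has no beta-hydrogen and is used in excess, couples with the enol triflate under zerovalent palladium carrying a bulky biaryl phosphine, as known for 2,6,6-trisubstituted cyclohexenyl triflates. This forms the C1'–C2' bond and reveals the tetrasubstituted alkene only after the last bromination; aqueous acetic acid then hydrolyses the silyl ester but not the aryl silyl ether.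

Step 20
Reactants: 31 3-{[(5S,6S)-5-bromo-6-{(3R)-3-bromo-3-[(2R,5S)-5-hydroxy-2,6,6-trimethyloxan-2-yl]propyl}-2,6-dimethylcyclohex-1-en-1-yl]methyl}-4-[(tert-butyldimethylsilyl)oxy]benzoic acid
Product: 33 O-tert-butyldimethylsilyl ether of the target, via mixed anhydride 32 (not isolated)
Conditions: 2,4,6-trichlorobenzoyl chloride, Et3N, THF, rt; then slow addition to DMAP, toluene, 80 °C (about 1 mM)
Reagents that add atoms: none
Why: Yamaguchi macrolactonization; the mixed anhydride is attacked by the C14' hydroxyl through the acylpyridinium ion to close the 15-membered ring. The alcohol is the nucleophile, so C14' keeps its configuration, and the tetrahydropyran and cyclohexene rings restrict the seco acid to few conformations.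

Step 21
Reactants: 33 O-tert-butyldimethylsilyl ether of the target
Product: 34 target
Conditions: Bu4NF, AcOH, THF, 0 °C
Reagents that add atoms: none
Why: Fluoride cleavage of an aryl silyl ether, buffered with acetic acid so that the macrolide ester and the bromides are not exposed to base. No strong acid is used, so the ortho-allylphenol is not driven to the chroman.

## Compound list

1 | 2-methylcyclohex-2-en-1-one | CC1=CCCCC1=O | starting material
2 | tetraallylstannane | C=CC[Sn](CC=C)(CC=C)CC=C | starting material
3 | (1S)-2-methyl-1-(prop-2-en-1-yl)cyclohex-2-en-1-ol | O[C@]1(CC=C)CCCC=C1C | intermediate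
4 | (2S,3S)-3-bromo-2-methyl-2-(prop-2-en-1-yl)cyclohexan-1-one | C=CC[C@]1(C)[C@@H](Br)CCCC1=O | intermediate
5 | lithium (5S,6S)-5-bromo-6-methyl-6-(prop-2-en-1-yl)cyclohex-1-en-1-olate | C=CC[C@]1(C)[C@@H](Br)CCC=C1O[Li] | intermediate
6 | (2S,3S)-3-bromo-2,6-dimethyl-2-(prop-2-en-1-yl)cyclohexan-1-one (both C6 epimers) | C=CC[C@]1(C)[C@@H](Br)CCC(C)C1=O | intermediate
7 | potassium (5S,6S)-5-bromo-2,6-dimethyl-6-(prop-2-en-1-yl)cyclohex-1-en-1-olate | C=CC[C@]1(C)[C@@H](Br)CCC(C)=C1O[K] | intermediate
8 | (5S,6S)-5-bromo-2,6-dimethyl-6-(prop-2-en-1-yl)cyclohex-1-en-1-yl trifluoromethanesulfonate | C=CC[C@]1(C)[C@@H](Br)CCC(C)=C1OS(=O)(=O)C(F)(F)F | intermediate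
9 | 9-{3-[(1S,6S)-6-bromo-1,3-dimethyl-2-(trifluoromethanesulfonyloxy)cyclohex-2-en-1-yl]propyl}-9-borabicyclo[3.3.1]nonane | C1CCC2CCCC1B2CCC[C@]3(C)[C@@H](Br)CCC(C)=C3OS(=O)(=O)C(F)(F)F | intermediate
10 | (5S,6S)-5-bromo-6-(3-hydroxypropyl)-2,6-dimethylcyclohex-1-en-1-yl trifluoromethanesulfonate | OCCC[C@]1(C)[C@@H](Br)CCC(C)=C1OS(=O)(=O)C(F)(F)F | intermediate
11 | (5S,6S)-5-bromo-2,6-dimethyl-6-(3-oxopropyl)cyclohex-1-en-1-yl trifluoromethanesulfonate | O=CCC[C@]1(C)[C@@H](Br)CCC(C)=C1OS(=O)(=O)C(F)(F)F | intermediate
12 | methyl 2-[bis(2,2,2-trifluoroethoxy)phosphoryl]propanoate | COC(=O)C(C)P(=O)(OCC(F)(F)F)OCC(F)(F)F | starting material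
13 | methyl (2Z)-5-[(1S,6S)-6-bromo-1,3-dimethyl-2-(trifluoromethanesulfonyloxy)cyclohex-2-en-1-yl]-2-methylpent-2-enoate | COC(=O)/C(C)=C\CC[C@]1(C)[C@@H](Br)CCC(C)=C1OS(=O)(=O)C(F)(F)F | intermediate
14 | (5S,6S)-5-bromo-6-[(3Z)-5-hydroxy-4-methylpent-3-en-1-yl]-2,6-dimethylcyclohex-1-en-1-yl trifluoromethanesulfonate | OC/C(C)=C\CC[C@]1(C)[C@@H](Br)CCC(C)=C1OS(=O)(=O)C(F)(F)F | intermediate
15 | (5S,6S)-5-bromo-6-[(3Z)-5-bromo-4-methylpent-3-en-1-yl]-2,6-dimethylcyclohex-1-en-1-yl trifluoromethanesulfonate | BrC/C(C)=C\CC[C@]1(C)[C@@H](Br)CCC(C)=C1OS(=O)(=O)C(F)(F)F | intermediate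
16 | ethyl (4Z)-7-[(1S,6S)-6-bromo-1,3-dimethyl-2-(trifluoromethanesulfonyloxy)cyclohex-2-en-1-yl]-4-methylhept-4-enoate | CCOC(=O)CC/C(C)=C\CC[C@]1(C)[C@@H](Br)CCC(C)=C1OS(=O)(=O)C(F)(F)F | intermediate
17 | (4Z)-7-[(1S,6S)-6-bromo-1,3-dimethyl-2-(trifluoromethanesulfonyloxy)cyclohex-2-en-1-yl]-4-methylhept-4-enoic acid | OC(=O)CC/C(C)=C\CC[C@]1(C)[C@@H](Br)CCC(C)=C1OS(=O)(=O)C(F)(F)F | intermediate
18 | (5S,6S)-5-bromo-6-{(3R)-3-bromo-3-[(2R)-2-methyl-5-oxooxolan-2-yl]propyl}-2,6-dimethylcyclohex-1-en-1-yl trifluoromethanesulfonate | O=C1CC[C@@](C)(O1)[C@H](Br)CC[C@]2(C)[C@@H](Br)CCC(C)=C2OS(=O)(=O)C(F)(F)F | intermediate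
19 | (4R,5R)-5-bromo-7-[(1S,6S)-6-bromo-1,3-dimethyl-2-(trifluoromethanesulfonyloxy)cyclohex-2-en-1-yl]-4-hydroxy-N-methoxy-N,4-dimethylheptanamide | CON(C)C(=O)CC[C@@](C)(O)[C@H](Br)CC[C@]1(C)[C@@H](Br)CCC(C)=C1OS(=O)(=O)C(F)(F)F | intermediate
20 | (4R,5R)-5-bromo-7-[(1S,6S)-6-bromo-1,3-dimethyl-2-(trifluoromethanesulfonyloxy)cyclohex-2-en-1-yl]-N-methoxy-N,4-dimethyl-4-(triethylsilyloxy)heptanamide | CON(C)C(=O)CC[C@@](C)(O[Si](CC)(CC)CC)[C@H](Br)CC[C@]1(C)[C@@H](Br)CCC(C)=C1OS(=O)(=O)C(F)(F)F | intermediate
21 | (5S,6S)-5-bromo-6-[(3R,4R)-3-bromo-4,8-dimethyl-7-oxo-4-(triethylsilyloxy)non-8-en-1-yl]-2,6-dimethylcyclohex-1-en-1-yl trifluoromethanesulfonate | CC(=C)C(=O)CC[C@@](C)(O[Si](CC)(CC)CC)[C@H](Br)CC[C@]1(C)[C@@H](Br)CCC(C)=C1OS(=O)(=O)C(F)(F)F | intermediate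
22 | (5S,6S)-5-bromo-6-[(3R,4R,7S)-3-bromo-7-hydroxy-4,8-dimethyl-4-(triethylsilyloxy)non-8-en-1-yl]-2,6-dimethylcyclohex-1-en-1-yl trifluoromethanesulfonate | CC(=C)[C@@H](O)CC[C@@](C)(O[Si](CC)(CC)CC)[C@H](Br)CC[C@]1(C)[C@@H](Br)CCC(C)=C1OS(=O)(=O)C(F)(F)F | intermediate
23 | (5S,6S)-5-bromo-6-[(3R,4R,7S)-3-bromo-4,7-dihydroxy-4,8-dimethylnon-8-en-1-yl]-2,6-dimethylcyclohex-1-en-1-yl trifluoromethanesulfonate | CC(=C)[C@@H](O)CC[C@@](C)(O)[C@H](Br)CC[C@]1(C)[C@@H](Br)CCC(C)=C1OS(=O)(=O)C(F)(F)F | intermediate
24 | {[(3S,6R)-6-{(1R)-1-bromo-3-[(1S,6S)-6-bromo-1,3-dimethyl-2-(trifluoromethanesulfonyloxy)cyclohex-2-en-1-yl]propyl}-3-hydroxy-2,6-dimethyloxan-2-yl]methyl}mercury trifluoroacetate (both C2 epimers of the oxane) | O[C@H]1CC[C@@](C)(OC1(C)C[Hg]OC(=O)C(F)(F)F)[C@H](Br)CC[C@]2(C)[C@@H](Br)CCC(C)=C2OS(=O)(=O)C(F)(F)F | intermediate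
25 | (5S,6S)-5-bromo-6-{(3R)-3-bromo-3-[(2R,5S)-5-hydroxy-2,6,6-trimethyloxan-2-yl]propyl}-2,6-dimethylcyclohex-1-en-1-yl trifluoromethanesulfonate | O[C@H]1CC[C@@](C)(OC1(C)C)[C@H](Br)CC[C@]2(C)[C@@H](Br)CCC(C)=C2OS(=O)(=O)C(F)(F)F | intermediate
26 | 4-hydroxy-3-methylbenzoic acid | Cc1cc(ccc1O)C(=O)O | starting material
27 | tert-butyldimethylsilyl 4-[(tert-butyldimethylsilyl)oxy]-3-methylbenzoate | Cc1cc(ccc1O[Si](C)(C)C(C)(C)C)C(=O)O[Si](C)(C)C(C)(C)C | intermediate
28 | tert-butyldimethylsilyl 3-(bromomethyl)-4-[(tert-butyldimethylsilyl)oxy]benzoate | BrCc1cc(ccc1O[Si](C)(C)C(C)(C)C)C(=O)O[Si](C)(C)C(C)(C)C | intermediate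
29 | {2-[(tert-butyldimethylsilyl)oxy]-5-[(tert-butyldimethylsilyloxy)carbonyl]benzyl}zinc bromide | Br[Zn]Cc1cc(ccc1O[Si](C)(C)C(C)(C)C)C(=O)O[Si](C)(C)C(C)(C)C | intermediate
30 | tert-butyldimethylsilyl 3-{[(5S,6S)-5-bromo-6-{(3R)-3-bromo-3-[(2R,5S)-5-hydroxy-2,6,6-trimethyloxan-2-yl]propyl}-2,6-dimethylcyclohex-1-en-1-yl]methyl}-4-[(tert-butyldimethylsilyl)oxy]benzoate | O[C@H]1CC[C@@](C)(OC1(C)C)[C@H](Br)CC[C@]2(C)[C@@H](Br)CCC(C)=C2Cc3cc(ccc3O[Si](C)(C)C(C)(C)C)C(=O)O[Si](C)(C)C(C)(C)C | intermediate
31 | 3-{[(5S,6S)-5-bromo-6-{(3R)-3-bromo-3-[(2R,5S)-5-hydroxy-2,6,6-trimethyloxan-2-yl]propyl}-2,6-dimethylcyclohex-1-en-1-yl]methyl}-4-[(tert-butyldimethylsilyl)oxy]benzoic acid | O[C@H]1CC[C@@](C)(OC1(C)C)[C@H](Br)CC[C@]2(C)[C@@H](Br)CCC(C)=C2Cc3cc(ccc3O[Si](C)(C)C(C)(C)C)C(=O)O | intermediate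
32 | mixed anhydride of 31 with 2,4,6-trichlorobenzoic acid | O[C@H]1CC[C@@](C)(OC1(C)C)[C@H](Br)CC[C@]2(C)[C@@H](Br)CCC(C)=C2Cc3cc(ccc3O[Si](C)(C)C(C)(C)C)C(=O)OC(=O)c4c(Cl)cc(Cl)cc4Cl | intermediate
33 | O-tert-butyldimethylsilyl ether of the target (6'S,7'S,10'R,11'R,14'S) | CC1=C2Cc3cc(ccc3O[Si](C)(C)C(C)(C)C)C(=O)O[C@H]3CC[C@@](C)(OC3(C)C)[C@H](Br)CC[C@]2(C)[C@@H](Br)CC1 | intermediate
34 | target (6'S,7'S,10'R,11'R,14'S) | CC1=C2Cc3cc(ccc3O)C(=O)O[C@H]3CC[C@@](C)(OC3(C)C)[C@H](Br)CC[C@]2(C)[C@@H](Br)CC1 | target

## Step count and least certain steps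

Total: 21 steps (19 in the main line, 2 for the arene building block). Longest linear sequence: 19 steps (steps 1–16 and 19–21).

**Step 12 (key step).** The most likely failure is incomplete facial discrimination. The two substituents on C11' (methyl and the carboxyethyl arm) differ little in size, and the alkene is trisubstituted, so the catalyst-bound pathway may not outrun the background reaction enough; the result would be contamination by the other anti diastereomer (10'S,11'S).

The fallback sets out from ester 16 and separates oxygen delivery from bromide delivery. Shi epoxidation (the L-fructose-derived ketone 1,2:4,5-di-O-isopropylidene-L-erythro-2,3-hexodiulo-2,6-pyranose, Oxone, buffered MeCN/H2O, 0 °C) should give ethyl 3-[(2R,3S)-3-{2-[(1S,6S)-6-bromo-1,3-dimethyl-2-(trifluoromethanesulfonyloxy)cyclohex-2-en-1-yl]ethyl}-2-methyloxiran-2-yl]propanoate F1. Opening at the secondary carbon C10' with Li2NiBr4 in THF proceeds with inversion and should give the bromohydrin ester ethyl (4R,5R)-5-bromo-7-[(1S,6S)-6-bromo-1,3-dimethyl-2-(trifluoromethanesulfonyloxy)cyclohex-2-en-1-yl]-4-hydroxy-4-methylheptanoate F2. A trace of p-toluenesulfonic acid closes F2 to lactone 18, where the route is rejoined. Syn epoxidation followed by SN2 opening is again a net anti addition to the (Z)-alkene.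

**Step 2.** The 1,2-allyl shift may be outrun by other fates of the bromonium ion. The free hydroxyl can capture it (bromo-epoxide), a proton can be lost from the C7' cation, or HBr traces can ionise the tertiary allylic alcohol. An sp3 allyl group is only a moderate migrating group.

The fallback sets out from alcohol 3. It is converted (Me3SiCl, imidazole) into trimethyl{[(1S)-2-methyl-1-(prop-2-en-1-yl)cyclohex-2-en-1-yl]oxy}silane F3, and the rearrangement is run on this silyl ether with NBS in CH2Cl2. The capped oxygen can no longer form an epoxide or deliver a proton, the shift is terminated by loss of the silyl group from the oxocarbenium ion, and the route is rejoined at ketone 4.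

**Step 13.** The hydroxy amide 19 may relactonize during work-up, before silylation can trap it. A gamma-hydroxy amide with a tertiary hydroxyl closes readily.

The fallback sets out from lactone 18 and avoids the amide. Reduction with i-Bu2AlH at −78 °C should give the lactol (5S,6S)-5-bromo-6-{(3R)-3-bromo-3-[(2R)-5-hydroxy-2-methyloxolan-2-yl]propyl}-2,6-dimethylcyclohex-1-en-1-yl trifluoromethanesulfonate F4. Excess isopropenylmagnesium bromide, kept at or below 0 °C so that the magnesium alkoxide does not close onto C10'–Br, should give the diol as a mixture of C14' epimers, (5S,6S)-5-bromo-6-[(3R,4R)-3-bromo-4,7-dihydroxy-4,8-dimethylnon-8-en-1-yl]-2,6-dimethylcyclohex-1-en-1-yl trifluoromethanesulfonate F5. MnO2 oxidises only the allylic alcohol to the hydroxy enone (5S,6S)-5-bromo-6-[(3R,4R)-3-bromo-4-hydroxy-4,8-dimethyl-7-oxonon-8-en-1-yl]-2,6-dimethylcyclohex-1-en-1-yl trifluoromethanesulfonate F6. The oxazaborolidine reduction of step 15 then returns diol 23.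

**Step 16.** Divalent mercury is halophilic and may assist ionisation of a C–Br bond. The organomercurial may also revert to alkene and alcohol during reduction.

The fallback sets out from diol 23 and uses a radical–polar crossover. The secondary allylic hydroxyl is silylated selectively (t-BuMe2SiCl, imidazole) to give (5S,6S)-5-bromo-6-[(3R,4R,7S)-3-bromo-7-[(tert-butyldimethylsilyl)oxy]-4-hydroxy-4,8-dimethylnon-8-en-1-yl]-2,6-dimethylcyclohex-1-en-1-yl trifluoromethanesulfonate F7. Cobalt-catalysed hydrogen-atom-transfer hydroalkoxylation ([N,N'-bis(3,5-di-tert-butylsalicylidene)cyclohexane-1,2-diaminato]cobalt, divalent cobalt; N-fluoro-2,4,6-trimethylpyridinium triflate; (Me2SiH)2O) should close the tetrahydropyran at C15' to give (5S,6S)-5-bromo-6-{(3R)-3-bromo-3-[(2R,5S)-5-[(tert-butyldimethylsilyl)oxy]-2,6,6-trimethyloxan-2-yl]propyl}-2,6-dimethylcyclohex-1-en-1-yl trifluoromethanesulfonate F8. The silyl ether prevents epoxide formation from the allylic oxygen. HF·pyridine then gives pyranol 25.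

**Step 20.** Oligomerisation may outrun ring closure. The C14' hydroxyl sits beside the gem-dimethyl carbon and is a slow nucleophile, and high dilution removes the option of forcing it with excess reagent.

The fallback sets out from pyranol 25 and reverses the order of the two unions, so that the hindered ester is made intermolecularly and the ring is closed by C–C coupling. Zinc reagent 29 is quenched with Bu3SnCl to give tert-butyldimethylsilyl 4-[(tert-butyldimethylsilyl)oxy]-3-[(tributylstannyl)methyl]benzoate F9. Aqueous acetic acid gives 4-[(tert-butyldimethylsilyl)oxy]-3-[(tributylstannyl)methyl]benzoic acid F10. Esterification of 25 with excess F10 (carbodiimide, DMAP) should give the stannyl ester (3S,6R)-6-{(1R)-1-bromo-3-[(1S,6S)-6-bromo-1,3-dimethyl-2-(trifluoromethanesulfonyloxy)cyclohex-2-en-1-yl]propyl}-2,2,6-trimethyloxan-3-yl 4-[(tert-butyldimethylsilyl)oxy]-3-[(tributylstannyl)methyl]benzoate F11. Intramolecular Stille coupling (Pd2(dba)3, AsPh3, LiCl, N-methylpyrrolidone, high dilution) then closes the ring to 33.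

## Further compounds

F1 | step 12 | ethyl 3-[(2R,3S)-3-{2-[(1S,6S)-6-bromo-1,3-dimethyl-2-(trifluoromethanesulfonyloxy)cyclohex-2-en-1-yl]ethyl}-2-methyloxiran-2-yl]propanoate | CCOC(=O)CC[C@@]1(C)O[C@H]1CC[C@]2(C)[C@@H](Br)CCC(C)=C2OS(=O)(=O)C(F)(F)F
F2 | step 12 | ethyl (4R,5R)-5-bromo-7-[(1S,6S)-6-bromo-1,3-dimethyl-2-(trifluoromethanesulfonyloxy)cyclohex-2-en-1-yl]-4-hydroxy-4-methylheptanoate | CCOC(=O)CC[C@@](C)(O)[C@H](Br)CC[C@]1(C)[C@@H](Br)CCC(C)=C1OS(=O)(=O)C(F)(F)F
F3 | step 2 | trimethyl{[(1S)-2-methyl-1-(prop-2-en-1-yl)cyclohex-2-en-1-yl]oxy}silane | C[Si](C)(C)O[C@]1(CC=C)CCCC=C1C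
F4 | step 13 | (5S,6S)-5-bromo-6-{(3R)-3-bromo-3-[(2R)-5-hydroxy-2-methyloxolan-2-yl]propyl}-2,6-dimethylcyclohex-1-en-1-yl trifluoromethanesulfonate (both anomers) | OC1CC[C@@](C)(O1)[C@H](Br)CC[C@]2(C)[C@@H](Br)CCC(C)=C2OS(=O)(=O)C(F)(F)F
F5 | step 13 | (5S,6S)-5-bromo-6-[(3R,4R)-3-bromo-4,7-dihydroxy-4,8-dimethylnon-8-en-1-yl]-2,6-dimethylcyclohex-1-en-1-yl trifluoromethanesulfonate (both C7 epimers of the chain) | CC(=C)C(O)CC[C@@](C)(O)[C@H](Br)CC[C@]1(C)[C@@H](Br)CCC(C)=C1OS(=O)(=O)C(F)(F)F
F6 | step 13 | (5S,6S)-5-bromo-6-[(3R,4R)-3-bromo-4-hydroxy-4,8-dimethyl-7-oxonon-8-en-1-yl]-2,6-dimethylcyclohex-1-en-1-yl trifluoromethanesulfonate | CC(=C)C(=O)CC[C@@](C)(O)[C@H](Br)CC[C@]1(C)[C@@H](Br)CCC(C)=C1OS(=O)(=O)C(F)(F)F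
F7 | step 16 | (5S,6S)-5-bromo-6-[(3R,4R,7S)-3-bromo-7-[(tert-butyldimethylsilyl)oxy]-4-hydroxy-4,8-dimethylnon-8-en-1-yl]-2,6-dimethylcyclohex-1-en-1-yl trifluoromethanesulfonate | CC(=C)[C@@H](O[Si](C)(C)C(C)(C)C)CC[C@@](C)(O)[C@H](Br)CC[C@]1(C)[C@@H](Br)CCC(C)=C1OS(=O)(=O)C(F)(F)F
F8 | step 16 | (5S,6S)-5-bromo-6-{(3R)-3-bromo-3-[(2R,5S)-5-[(tert-butyldimethylsilyl)oxy]-2,6,6-trimethyloxan-2-yl]propyl}-2,6-dimethylcyclohex-1-en-1-yl trifluoromethanesulfonate | CC(C)(C)[Si](C)(C)O[C@H]1CC[C@@](C)(OC1(C)C)[C@H](Br)CC[C@]2(C)[C@@H](Br)CCC(C)=C2OS(=O)(=O)C(F)(F)F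
F9 | step 20 | tert-butyldimethylsilyl 4-[(tert-butyldimethylsilyl)oxy]-3-[(tributylstannyl)methyl]benzoate | CCCC[Sn](CCCC)(CCCC)Cc1cc(ccc1O[Si](C)(C)C(C)(C)C)C(=O)O[Si](C)(C)C(C)(C)C
F10 | step 20 | 4-[(tert-butyldimethylsilyl)oxy]-3-[(tributylstannyl)methyl]benzoic acid | CCCC[Sn](CCCC)(CCCC)Cc1cc(ccc1O[Si](C)(C)C(C)(C)C)C(=O)O
F11 | step 20 | (3S,6R)-6-{(1R)-1-bromo-3-[(1S,6S)-6-bromo-1,3-dimethyl-2-(trifluoromethanesulfonyloxy)cyclohex-2-en-1-yl]propyl}-2,2,6-trimethyloxan-3-yl 4-[(tert-butyldimethylsilyl)oxy]-3-[(tributylstannyl)methyl]benzoate | CCCC[Sn](CCCC)(CCCC)Cc1cc(ccc1O[Si](C)(C)C(C)(C)C)C(=O)O[C@H]2CC[C@@](C)(OC2(C)C)[C@H](Br)CC[C@]3(C)[C@@H](Br)CCC(C)=C3OS(=O)(=O)C(F)(F)F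
A1 | alternative 1 | bromomethyl ketone with C2' arylmethyl, C7' quaternary centre and vinyl group | BrCC(=O)[C@H](Cc1cc(ccc1O[Si](C)(C)C(C)(C)C)C(=O)OC)[C@@](C)(C=C)CCCO[Si](C)(C)C(C)(C)C
A2 | alternative 1 | 4-bromocyclohexanone with C7' quaternary centre and C2' arylmethyl | O=C1CC[C@H](Br)[C@@](C)(CCCO[Si](C)(C)C(C)(C)C)[C@H]1Cc1cc(ccc1O[Si](C)(C)C(C)(C)C)C(=O)OC
A3 | alternative 2 | 19-membered macrolactone diene (2'E,6'E), phenol as acetate | C/C1=C\Cc2cc(ccc2OC(C)=O)C(=O)O[C@H]2CC[C@@](C)(OC2(C)C)[C@H](Br)CC/C(C)=C/CC1
A4 | alternative 2 | O-acetate of the target | CC1=C2Cc3cc(ccc3OC(C)=O)C(=O)O[C@H]3CC[C@@](C)(OC3(C)C)[C@H](Br)CC[C@]2(C)[C@@H](Br)CC1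
A5 | alternative 3 | coumalate ester of the C14' alcohol carrying a triisopropylsiloxyalkyne on C1' | O=c1ccc(co1)C(=O)O[C@H]2CC[C@@](C)(OC2(C)C)[C@H](Br)CC[C@]3(C)[C@@H](Br)CCC(C)=C3CC#CO[Si](C(C)C)(C(C)C)C(C)C
A6 | alternative 3 | O-triisopropylsilyl ether of the target | CC1=C2Cc3cc(ccc3O[Si](C(C)C)(C(C)C)C(C)C)C(=O)O[C@H]3CC[C@@](C)(OC3(C)C)[C@H](Br)CC[C@]2(C)[C@@H](Br)CC1
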